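**Strategy.** Everything rests on the C3–C1′ disconnection. C3, the tertiary carbinol carbon of the pyranone ring between C4 (C=O) and C2 (CH2–O1), is traced back to the ketone of an α-keto ester whose ester carbon is the future C4 and whose CH2 already carries the ring-A oxygen. C1′ of ring B lies ortho to the 2′-OH and para to the 4′-OMe, the most nucleophilic site of that phenol. One catalytic enantioselective ortho-Friedel–Crafts hydroxyalkylation therefore joins both halves and sets the (S)-quaternary carbinol. The precursor pair is an open-chain aryloxypyruvate and a simple 3-methoxy-2-(MOM-oxy)phenol; Parham cyclisation then closes ring C, and the prenyl group enters last at C5′.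

Key step: step 7

Assumption: C3 of the target is (S) (CIP: OH > C4 > C2 > C1′), which requires Re-face attack on the keto ester; the quinine-derived squaramide is assumed to give this sense by analogy, otherwise its quinidine-derived pseudo-enantiomer is used.

Step 1
Reactants: 1 o-vanillin (2-hydroxy-3-methoxybenzaldehyde)
Product: 2 3-methoxy-2-(methoxymethoxy)benzaldehyde
Conditions: MOMCl, K2CO3, acetone, 0 °C → 50 °C
Reagents that add atoms: chloromethyl methyl ether (MOMCl), COCCl
Why: Williamson-type O-alkylation of the phenoxide with the reactive α-chloro ether caps the future 3′-oxygen as a base-stable MOM acetal and leaves the aldehyde untouched.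

Step 2
Reactants: 2 3-methoxy-2-(methoxymethoxy)benzaldehyde
Product: 4 3-methoxy-2-(methoxymethoxy)phenol, via aryl formate 3 (not isolated)
Conditions: mCPBA, CH2Cl2, 0 °C → rt; then K2CO3 (cat.), MeOH, rt
Reagents that add atoms: meta-chloroperoxybenzoic acid (mCPBA), OOC(=O)c1cccc(Cl)c1
Why: Baeyer–Villiger (Dakin-type) oxidation in which the electron-rich ortho-alkoxyaryl group migrates in the Criegee intermediate should give formate 3, whose mild methanolysis frees the phenol that becomes the 2′-OH.

Step 3
Reactants: 5 resorcinol monobenzoate (3-hydroxyphenyl benzoate)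
Product: 6 2-bromo-5-hydroxyphenyl benzoate
Conditions: NBS (1.0 equiv), MeCN, 0 °C → rt
Reagents that add atoms: N-bromosuccinimide (NBS), O=C1CCC(=O)N1Br
Why: Electrophilic aromatic bromination in which the free OH dominates over the weakly donating benzoyloxy group and directs NBS to its para position, so that bromine should end up ortho to the ester oxygen (the future O1).

Step 4
Reactants: 6 2-bromo-5-hydroxyphenyl benzoate
Product: 8 2-bromo-5-(methoxymethoxy)phenol, via MOM-protected bromophenyl benzoate 7 (not isolated)
Conditions: MOMCl, i-Pr2NEt, CH2Cl2, 0 °C → rt; then NaOMe, MeOH, rt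
Reagents that add atoms: chloromethyl methyl ether (MOMCl), COCCl
Why: MOM protection of the free phenol followed in the same flask by methanolysis (transesterification) of the aryl benzoate, to which the MOM acetal is inert, should unmask only the oxygen ortho to bromine.

Step 5
Reactants: 8 2-bromo-5-(methoxymethoxy)phenol; 9 methyl glycidate (methyl oxirane-2-carboxylate, racemic)
Product: 10 methyl 3-[2-bromo-5-(methoxymethoxy)phenoxy]-2-hydroxypropanoate (racemic)
Conditions: CsF (0.2 equiv), DMF, 60 °C
Reagents that add atoms: none
Why: Base-catalysed SN2 opening of the glycidic ester by the phenoxide at the unsubstituted C3 (a known reaction of phenols with methyl glycidate) builds O1–C2–C3–C4 in one step, and the racemic carbinol is oxidised in the next step.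

Step 6
Reactants: 10 methyl 3-[2-bromo-5-(methoxymethoxy)phenoxy]-2-hydroxypropanoate
Product: 11 methyl 3-[2-bromo-5-(methoxymethoxy)phenoxy]-2-oxopropanoate
Conditions: Dess–Martin periodinane, CH2Cl2, rt (used directly)
Reagents that add atoms: none
Why: Dess–Martin oxidation converts the secondary α-hydroxy ester into the α-keto ester under neutral conditions that tolerate the MOM ether and the aryl bromide.

Step 7
Reactants: 4 3-methoxy-2-(methoxymethoxy)phenol (1.5 equiv); 11 methyl 3-[2-bromo-5-(methoxymethoxy)phenoxy]-2-oxopropanoate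
Product: 12 methyl (2S)-3-[2-bromo-5-(methoxymethoxy)phenoxy]-2-hydroxy-2-[2-hydroxy-4-methoxy-3-(methoxymethoxy)phenyl]propanoate
Conditions: quinine-derived 3,5-bis(trifluoromethyl)phenyl squaramide (10 mol%), 4 Å MS, toluene, −20 °C → rt
Reagents that add atoms: none
Why: The quinuclidine nitrogen of the catalyst hydrogen-bonds to (partially deprotonates) the OH of 4 while the squaramide N–H pair binds the 1,2-dicarbonyl of 11, and within this ternary complex C6 of 4 attacks the ketone carbon, after which tautomerisation of the cyclohexadienone restores the phenol. The closest known reaction type is the organocatalytic enantioselective ortho-Friedel–Crafts hydroxyalkylation of phenols and naphthols with α-keto esters (notably trifluoropyruvates) and isatins. No ring is closed. The new quaternary stereocentre is under catalyst control: the cinchona scaffold should shield the Si face of the bound ketone so that the arene adds to the Re face (O > CO2Me > CH2OAr) and gives (S). The step needs ortho- rather than para- or O-attack and reaction of the phenol rather than of ring A; the OH···N hydrogen bond delivers the electrophile to the ortho carbon, which is also para to OMe and thus the electronically preferred site, and ring A of 11 has no free OH that the base could activate. Aryl bromide, MOM acetals and ester are inert under these neutral conditions.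

Step 8
Reactants: 12 methyl (2S)-3-[2-bromo-5-(methoxymethoxy)phenoxy]-2-hydroxy-2-[2-hydroxy-4-methoxy-3-(methoxymethoxy)phenyl]propanoate
Product: 14 (3S)-3-hydroxy-3-[2-hydroxy-4-methoxy-3-(methoxymethoxy)phenyl]-7-(methoxymethoxy)chroman-4-one, via trilithiated aryllithium 13 (not isolated)
Conditions: MeLi (2.1 equiv), THF, −78 °C; n-BuLi (1.2 equiv), −78 → −30 °C; aq. NH4Cl
Reagents that add atoms: none
Why: Parham cyclisation: after both OH groups are deprotonated, bromine–lithium exchange (faster than addition to the ester at −78 °C) gives aryllithium 13, which acylates itself at the ester through a six-membered transition state to form C4–C4a, and C3 bears no α-hydrogen so its configuration is untouched.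

Step 9
Reactants: 14 (3S)-3-hydroxy-3-[2-hydroxy-4-methoxy-3-(methoxymethoxy)phenyl]-7-(methoxymethoxy)chroman-4-one
Product: 15 (3S)-3-[5-bromo-2-hydroxy-4-methoxy-3-(methoxymethoxy)phenyl]-3-hydroxy-7-(methoxymethoxy)chroman-4-one
Conditions: NBS (1.05 equiv), MeCN, −20 °C
Reagents that add atoms: N-bromosuccinimide (NBS), O=C1CCC(=O)N1Br
Why: Electrophilic aromatic bromination: with C1′ now substituted, C5′ (para to the free 2′-OH and ortho to OMe) is the only activated open position, and ring A is deactivated by the C4 carbonyl.

Step 10
Reactants: 15 (3S)-3-[5-bromo-2-hydroxy-4-methoxy-3-(methoxymethoxy)phenyl]-3-hydroxy-7-(methoxymethoxy)chroman-4-one; 16 prenylboronic acid pinacol ester (4,4,5,5-tetramethyl-2-(3-methylbut-2-en-1-yl)-1,3,2-dioxaborolane)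
Product: 17 (3S)-3-hydroxy-3-[2-hydroxy-4-methoxy-3-(methoxymethoxy)-5-(3-methylbut-2-en-1-yl)phenyl]-7-(methoxymethoxy)chroman-4-one
Conditions: Pd-PEPPSI-IPent (3 mol%), K3PO4 (aq), THF, 60 °C
Reagents that add atoms: none
Why: Suzuki–Miyaura coupling of the aryl bromide with prenyl-Bpin, in which the bulky NHC–Pd catalyst should let the allyl-palladium intermediate equilibrate and reductively eliminate at the unsubstituted terminus to give the linear prenyl arene.

Step 11
Reactants: 17 (3S)-3-hydroxy-3-[2-hydroxy-4-methoxy-3-(methoxymethoxy)-5-(3-methylbut-2-en-1-yl)phenyl]-7-(methoxymethoxy)chroman-4-one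
Product: 18 (3S)-3-[2,3-dihydroxy-4-methoxy-5-(3-methylbut-2-en-1-yl)phenyl]-3,7-dihydroxychroman-4-one (CNP0275486.1)
Conditions: HCl (1.25 M in MeOH), THF, 35 °C, under argon
Reagents that add atoms: none
Why: Acid-catalysed acetal exchange with methanol removes both MOM groups, while the prenyl group (flanked by OMe and H, no neighbouring free OH) cannot cyclise to a chroman and C3, lacking an α-hydrogen, cannot epimerise.

**Compound list**

1 | o-vanillin (2-hydroxy-3-methoxybenzaldehyde) | COc1cccc(C=O)c1O | starting material
2 | 3-methoxy-2-(methoxymethoxy)benzaldehyde | COCOc1c(OC)cccc1C=O | intermediate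
3 | 3-methoxy-2-(methoxymethoxy)phenyl formate | COCOc1c(OC)cccc1OC=O | intermediate (not isolated)
4 | 3-methoxy-2-(methoxymethoxy)phenol | COCOc1c(OC)cccc1O | intermediate
5 | resorcinol monobenzoate (3-hydroxyphenyl benzoate) | Oc1cccc(OC(=O)c2ccccc2)c1 | starting material
6 | 2-bromo-5-hydroxyphenyl benzoate | Oc1ccc(Br)c(OC(=O)c2ccccc2)c1 | intermediate
7 | 2-bromo-5-(methoxymethoxy)phenyl benzoate | COCOc1ccc(Br)c(OC(=O)c2ccccc2)c1 | intermediate (not isolated)
8 | 2-bromo-5-(methoxymethoxy)phenol | COCOc1ccc(Br)c(O)c1 | intermediate
9 | methyl glycidate (methyl oxirane-2-carboxylate, racemic) | COC(=O)C1CO1 | starting material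
10 | methyl 3-[2-bromo-5-(methoxymethoxy)phenoxy]-2-hydroxypropanoate (racemic) | COCOc1ccc(Br)c(OCC(O)C(=O)OC)c1 | intermediate
11 | methyl 3-[2-bromo-5-(methoxymethoxy)phenoxy]-2-oxopropanoate | COCOc1ccc(Br)c(OCC(=O)C(=O)OC)c1 | intermediate
12 | methyl (2S)-3-[2-bromo-5-(methoxymethoxy)phenoxy]-2-hydroxy-2-[2-hydroxy-4-methoxy-3-(methoxymethoxy)phenyl]propanoate | COc1ccc([C@](C(=O)OC)(O)COc2cc(OCOC)ccc2Br)c(O)c1OCOC | intermediate
13 | trilithiated form of 12 (Br replaced by Li, both OH as OLi) | COc1ccc([C@](C(=O)OC)(O[Li])COc2cc(OCOC)ccc2[Li])c(O[Li])c1OCOC | intermediate (not isolated)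
14 | (3S)-3-hydroxy-3-[2-hydroxy-4-methoxy-3-(methoxymethoxy)phenyl]-7-(methoxymethoxy)chroman-4-one | COc1ccc([C@]2(O)COc3cc(OCOC)ccc3C2=O)c(O)c1OCOC | intermediate
15 | (3S)-3-[5-bromo-2-hydroxy-4-methoxy-3-(methoxymethoxy)phenyl]-3-hydroxy-7-(methoxymethoxy)chroman-4-one | COc1c(Br)cc([C@]2(O)COc3cc(OCOC)ccc3C2=O)c(O)c1OCOC | intermediate
16 | prenylboronic acid pinacol ester | CC(C)=CCB1OC(C)(C)C(C)(C)O1 | starting material
17 | (3S)-3-hydroxy-3-[2-hydroxy-4-methoxy-3-(methoxymethoxy)-5-(3-methylbut-2-en-1-yl)phenyl]-7-(methoxymethoxy)chroman-4-one | COc1c(CC=C(C)C)cc([C@]2(O)COc3cc(OCOC)ccc3C2=O)c(O)c1OCOC | intermediate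
18 | (3S)-3-[2,3-dihydroxy-4-methoxy-5-(3-methylbut-2-en-1-yl)phenyl]-3,7-dihydroxychroman-4-one | COc1c(CC=C(C)C)cc([C@]2(O)COc3cc(O)ccc3C2=O)c(O)c1O | target

**Totals.** Total step count: 11. Longest linear sequence: 9 steps (steps 3–11, from resorcinol monobenzoate 5).

**Steps most likely to fail**

Step 7. The non-fluorinated, enolisable keto ester may turn over slowly, with amine-induced self-aldol outrunning arylation; attack may leak to the position para to OH; facial discrimination may be poor. The fallback replaces catalyst control by auxiliary control on a magnesium phenoxide template. It sets out from hydroxy ester 10: saponification (LiOH, THF/H2O) should give 3-[2-bromo-5-(methoxymethoxy)phenoxy]-2-hydroxypropanoic acid F1. Esterification with (1S,2R,5S)-8-phenylmenthol (DCC, DMAP) should give the 8-phenylmenthyl hydroxy ester F2 (C2 epimers, inconsequential), and Dess–Martin oxidation the 8-phenylmenthyl keto ester F3. The bromomagnesium phenoxide of 4 (EtMgBr, then CH2Cl2, −20 °C) should add to F3 through a six-membered magnesium chelate that enforces ortho attack, while the cumyl phenyl group shields one face of the chelated keto ester, to give the (S)-configured 8-phenylmenthyl adduct F4. This auxiliary antipode is chosen on the expectation, by analogy with additions to 8-phenylmenthyl glyoxylates and pyruvates, that the open face is Re; the (1R,2S,5R)-auxiliary is used if the sense proves opposite. F4 is submitted to step 8, in which the auxiliary alkoxide is the leaving group, and the route is rejoined at chromanone 14.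

Step 8. The aryllithium may be quenched by hydroxyls that were not fully deprotonated, exchange may be sluggish inside an aggregated polyanion, or the alkyllithium may add to the ester. The fallback uses a protected substrate instead of a polyanion. From 12, N,O-bis(trimethylsilyl)acetamide should give the bis(trimethylsilyl) ether F5. t-BuLi (2 equiv, THF, −78 °C) should effect exchange and cyclisation to the bis-silylated chromanone F6. Dilute aqueous citric acid in the work-up removes both silyl groups, and the route is rejoined at 14.

Step 10. Transmetalation and reductive elimination may proceed through the γ-terminus and give the reverse-prenyl isomer, or oxidative addition into the electron-rich, ortho-substituted bromophenoxide may be slow and lead to protodebromination. The fallback is sigmatropic instead of a cross-coupling and sets out from 14, skipping step 9. O-Alkylation of the 2′-OH with prenyl bromide (K2CO3, acetone) should give the 2′-O-prenyl ether F7. Heating (N,N-diethylaniline, 180 °C) should trigger a para-Claisen–Cope sequence: both ortho positions (C1′, C3′) are blocked, so two consecutive [3,3] shifts deliver the prenyl group with linear connectivity to C5′. The route is rejoined at 17.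

**Further compounds**

F1 | step 7 | 3-[2-bromo-5-(methoxymethoxy)phenoxy]-2-hydroxypropanoic acid (racemic) | COCOc1ccc(Br)c(OCC(O)C(=O)O)c1
F2 | step 7 | (1S,2R,5S)-5-methyl-2-(2-phenylpropan-2-yl)cyclohexyl 3-[2-bromo-5-(methoxymethoxy)phenoxy]-2-hydroxypropanoate (C2 epimers) | COCOc1ccc(Br)c(OCC(O)C(=O)O[C@H]2C[C@@H](C)CC[C@@H]2C(C)(C)c2ccccc2)c1
F3 | step 7 | (1S,2R,5S)-5-methyl-2-(2-phenylpropan-2-yl)cyclohexyl 3-[2-bromo-5-(methoxymethoxy)phenoxy]-2-oxopropanoate | COCOc1ccc(Br)c(OCC(=O)C(=O)O[C@H]2C[C@@H](C)CC[C@@H]2C(C)(C)c2ccccc2)c1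
F4 | step 7 | (1S,2R,5S)-5-methyl-2-(2-phenylpropan-2-yl)cyclohexyl (2S)-3-[2-bromo-5-(methoxymethoxy)phenoxy]-2-hydroxy-2-[2-hydroxy-4-methoxy-3-(methoxymethoxy)phenyl]propanoate | COc1ccc([C@](C(=O)O[C@H]2C[C@@H](C)CC[C@@H]2C(C)(C)c2ccccc2)(O)COc2cc(OCOC)ccc2Br)c(O)c1OCOC
F5 | step 8 | methyl (2S)-3-[2-bromo-5-(methoxymethoxy)phenoxy]-2-[4-methoxy-3-(methoxymethoxy)-2-(trimethylsilyloxy)phenyl]-2-(trimethylsilyloxy)propanoate | COc1ccc([C@](C(=O)OC)(O[Si](C)(C)C)COc2cc(OCOC)ccc2Br)c(O[Si](C)(C)C)c1OCOC
F6 | step 8 | (3S)-7-(methoxymethoxy)-3-[4-methoxy-3-(methoxymethoxy)-2-(trimethylsilyloxy)phenyl]-3-(trimethylsilyloxy)chroman-4-one | COc1ccc([C@]2(O[Si](C)(C)C)COc3cc(OCOC)ccc3C2=O)c(O[Si](C)(C)C)c1OCOC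
F7 | step 10 | (3S)-3-hydroxy-3-[4-methoxy-3-(methoxymethoxy)-2-(3-methylbut-2-en-1-yloxy)phenyl]-7-(methoxymethoxy)chroman-4-one | COc1ccc([C@]2(O)COc3cc(OCOC)ccc3C2=O)c(OCC=C(C)C)c1OCOC
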